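## Retrosynthetic overview

1. Target 35 ⇒ bis-lactone 33 by late C20 methylation trans to C18; pendant lactone (ring E) from the C3 aldehyde 27 by asymmetric carbonyl allylation, hydroboration and oxidative lactonization.
2. 27 ⇒ tetracycle 25 (Vilsmeier formylation) ⇒ keto aldehyde 20: Paal–Knorr closes the pyrrole (ring A), then N-alkylation by the chlorobutyl arm closes the azepine (ring B).
3. 20 ⇒ keto lactone 16 (C1 allylation, ozonolysis) ⇒ Michael adduct 11 (C11 ketal unveiled, reduced, lactonized to ring D).
4. Key disconnection C12–C13: intermolecular Michael addition of the lithium enolate of tert-butyl propanoate 8 to the chiral enone 7.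
5. 7 ⇒ quinone monoketal 2 (catalytic asymmetric ethyl conjugate addition, then α′-alkylation with 5). Ring order: C (from the arene) → D → A → B → E.

Conventions: locants follow the target skeleton. N4; pyrrole C1, C2, C3, C9a; azepine C5–C8; C9 (H), C10 (Et), C11 (O), C12; C13 (Me) and C14 (C=O) of ring D; C18 (O), C19, C20 (Me), C21 (C=O) of ring E. Target: 9R,10R,11S,12R,13R,18R,20S. The β face of ring C is the face carrying the C9 side chain. The "core array" means 9β side chain, 10α ethyl, 11β oxygen, 12β C13 (ring D cis-fused).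

Assumption: the (S,R,R)-phosphoramidite ligand delivers ethyl to the same enone face of 2 as it does with cyclohex-2-enone, which gives (R)-4; if the rotation shows the opposite sense, the mirror-image ligand is used and nothing else changes.

## Route

Step 1
Reactants: 1 4-methoxyphenol
Product: 2 4,4-dimethoxycyclohexa-2,5-dien-1-one
Conditions: PhI(OAc)2, MeOH, 0 °C to rt
Reagents that add atoms: methanol CO
Why: Oxidative dearomatization of a para-alkoxyphenol by the hypervalent iodine reagent, with methanol trapping the phenoxonium ion as the quinone monoketal; no stereocentre is formed.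

Step 2
Reactants: 2 4,4-dimethoxycyclohexa-2,5-dien-1-one
Product: 4 (R)-5-ethyl-4,4-dimethoxycyclohex-2-en-1-one, via ethylzinc enolate 3 (not isolated)
Conditions: Et2Zn (1.3 equiv), Cu(OTf)2 (2 mol %), (S)-1,1′-binaphthalene-2,2′-diyl N,N-bis[(R)-1-phenylethyl]phosphoramidite (4 mol %), toluene, −25 °C; aq. NH4Cl
Reagents that add atoms: diethylzinc CC[Zn]CC
Why: Copper-catalysed enantioselective conjugate addition of Et2Zn to one enone of the prochiral dienone sets C10 (R) under ligand control, and the mono-adduct is much less reactive than the dienone, so addition stops at 4.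

Step 3
Reactants: 4 (R)-5-ethyl-4,4-dimethoxycyclohex-2-en-1-one; 5 1-chloro-4-iodobutane
Product: 7 (5R,6R)-6-(4-chlorobutyl)-5-ethyl-4,4-dimethoxycyclohex-2-en-1-one, via lithium dienolate 6 (not isolated)
Conditions: LiN(iPr)2 (1.05 equiv), THF, −78 °C; then 5 (1.5 equiv), DMPU, −78 to −20 °C
Reagents that add atoms: none
Why: Kinetic α′-deprotonation gives the cross-conjugated dienolate (the ketal carbon has no γ-hydrogen), and SN2 enolate alkylation at the iodide end of 5 occurs anti to the neighbouring ethyl group, setting C9 trans to C10, which is also the thermodynamically preferred diequatorial arrangement.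

Step 4
Reactants: 7 (5R,6R)-6-(4-chlorobutyl)-5-ethyl-4,4-dimethoxycyclohex-2-en-1-one; 8 tert-butyl propanoate
Product: 11 tert-butyl 2-[(1S,3R,4R)-4-(4-chlorobutyl)-3-ethyl-2,2-dimethoxy-5-oxocyclohexyl]propanoate (C13 epimers), via lithium propanoate enolate 9 (not isolated), via lithium ketone enolate 10 (not isolated)
Conditions: 8, LiN(iPr)2, THF, −78 °C; then 7, DMPU, −78 to −40 °C; aq. NH4Cl at −78 °C
Reagents that add atoms: none
Why: Intermolecular Michael addition in which the small ester enolate attacks C12 of the half-chair enone axially, anti to the equatorial C10 ethyl group (the trans-3,5 rule) and away from the axial ketal methoxy group, setting C12 β irreversibly because a ketone enolate is formed from an ester enolate; C13 arises as an epimer mixture that is corrected in step 12.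

Step 5
Reactants: 11 Michael adduct
Product: 13 tert-butyl 2-[4-(4-chlorobutyl)-3-ethyl-5-hydroxy-2-oxocyclohexyl]propanoate (core array; C9a and C13 epimers), via hydroxy ketal 12 (not isolated)
Conditions: NaBH4, MeOH, 0 °C; then 1 M aq. HCl, THF, rt
Reagents that add atoms: water O
Why: Chemoselective borohydride reduction masks the C9a ketone as an alcohol (its configuration is irrelevant because it is reoxidized in step 7), so that acid-catalysed ketal hydrolysis unveils C11 as the only ketone.

Step 6
Reactants: 13 hydroxy ketone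
Product: 15 hydroxy lactone (ring D cis-fused on ring C; 9a-hydroxyl; core array; C13 epimers), via diol ester 14 (not isolated)
Conditions: NaBH4, MeOH, −20 °C; then TFA, CH2Cl2, 0 °C to rt
Reagents that add atoms: none
Why: Diastereoselective hydride reduction in which, in the chair with the C9 and C10 groups equatorial, the C12 side chain is axial and hydride adds axially from the opposite α face, giving the equatorial C11 alcohol cis to C13 and trans to ethyl, which then lactonizes under acid (transesterification with loss of the tert-butyl group) to the cis-fused ring D; any trans alcohol cannot give the cis lactone and is removed by chromatography.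

Step 7
Reactants: 15 hydroxy lactone
Product: 16 keto lactone (C9a ketone; core array; C13 epimers)
Conditions: Dess–Martin periodinane, NaHCO3, CH2Cl2, rt
Reagents that add atoms: none
Why: Dess–Martin oxidation of the only secondary alcohol regenerates the C9a ketone without touching the lactone or the alkyl chloride.

Step 8
Reactants: 16 keto lactone
Product: 18 C1-allyl keto lactone (C1 and C13 epimers), via lithium enolate 17 (not isolated)
Conditions: LiN(iPr)2 (1.05 equiv), THF, −78 °C; allyl bromide, DMPU, −78 to −30 °C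
Reagents that add atoms: allyl bromide C=CCBr
Why: Kinetic deprotonation removes the C1 methylene proton of the ketone (more acidic than the lactone α-H and faster than the tertiary C9–H) and the enolate is allylated (enolate alkylation); the C1 configuration is irrelevant because C1 becomes aromatic.

Step 9
Reactants: 18 C1-allyl keto lactone
Product: 20 keto aldehyde (C1–CH2–CHO), via ozonide 19 (not isolated)
Conditions: O3, CH2Cl2, −78 °C; then Me2S, −78 °C to rt
Reagents that add atoms: ozone [O-][O+]=O
Why: Ozonolysis with reductive work-up cleaves the terminal alkene to the aldehyde, giving the 1,4-keto aldehyde needed for ring A while ketone, lactone and chloride are inert.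

Step 10
Reactants: 20 keto aldehyde
Product: 21 NH-pyrrole (4,5,6,7-tetrahydroindole fused to ring D, with the 4-chlorobutyl arm on C9; C13 epimers)
Conditions: NH4OAc (5 equiv), AcOH, rt to 50 °C
Reagents that add atoms: ammonium acetate [NH4+].CC(=O)[O-]
Why: Paal–Knorr pyrrole synthesis in which ammonia condenses with the 1,4-dicarbonyl unit and double dehydration aromatizes ring A, removing the C1 stereocentre and fixing C9 (trans to C10, the favoured arrangement) as a non-enolizable centre.

Step 11
Reactants: 21 NH-pyrrole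
Product: 23 tetracyclic pyrrole lactone (rings A–D; C13 epimers), via sodium pyrrolide 22 (not isolated)
Conditions: NaH (1.2 equiv), NaI (10 mol %), DMF (0.01 M), 0 to 60 °C
Reagents that add atoms: none
Why: Intramolecular N-alkylation (7-exo-tet SN2, iodide-assisted) of the pyrrolide, the most acidic site, closes the azepine ring B under high dilution.

Step 12
Reactants: 23 tetracyclic pyrrole lactone (C13 epimers)
Product: 25 (13R)-tetracyclic pyrrole lactone (single isomer; methyl on the concave face of ring D), via lithium lactone enolate 24 (not isolated)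
Conditions: LiN(iPr)2 (1.2 equiv), THF, −78 °C; then AcOH in THF, −78 °C
Reagents that add atoms: none
Why: Kinetic protonation of the lactone enolate from the convex (exo) face of the cis-fused ring D places the C13 methyl on the concave face, cis to C1 and with H13 cis to H12, converging both epimers on 13R.

Step 13
Reactants: 25 (13R)-tetracyclic pyrrole lactone
Product: 27 C3-carbaldehyde of 25, via iminium chloride 26 (not isolated)
Conditions: POCl3, DMF, 1,2-dichloroethane, 0 °C to rt; then aq. NaOAc
Reagents that add atoms: N,N-dimethylformamide CN(C)C=O; water O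
Why: Vilsmeier–Haack formylation takes place at the only free α-position (C3) of the electron-rich pyrrole, and neither the lactone nor C13 is affected.

Step 14
Reactants: 27 C3-carbaldehyde
Product: 29 (18R)-homoallylic alcohol (C3–CH(OH)–CH2–CH=CH2), via borinate 28 (not isolated)
Conditions: (+)-B-allyldiisopinocampheylborane [from (−)-α-pinene], Et2O, −78 °C; then H2O2, pH 7 phosphate buffer, MeOH, 0 °C
Reagents that add atoms: (+)-B-allyldiisopinocampheylborane C=CCB([C@H]1C[C@H]2C[C@@H]([C@@H]1C)C2(C)C)[C@H]1C[C@H]2C[C@@H]([C@@H]1C)C2(C)C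
Why: Brown asymmetric carbonyl allylation in which the reagent from (−)-α-pinene delivers allyl to the Re face of the aldehyde through a chair Zimmerman–Traxler transition state, setting C18 as R under reagent control.

Step 15
Reactants: 29 (18R)-homoallylic alcohol
Product: 31 (18R)-1,4-diol (C3–CH(OH)–CH2–CH2–CH2OH), via bis-boryl adduct 30 (not isolated)
Conditions: 9-borabicyclo[3.3.1]nonane (2.5 equiv), THF, 0 °C to rt; then aq. NaOAc, 30% H2O2, 0 °C
Reagents that add atoms: hydrogen peroxide OO
Why: Anti-Markovnikov hydroboration–oxidation of the terminal alkene with the bulky borane gives the primary alcohol, the lactone and pyrrole are inert to the borane, and the buffered peroxide avoids lactone hydrolysis.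

Step 16
Reactants: 31 (18R)-1,4-diol
Product: 33 bis-lactone lacking the C20 methyl (ring E closed; 18R), via lactol 32 (not isolated)
Conditions: [Cu(MeCN)4]OTf (5 mol %), 2,2′-bipyridine (5 mol %), 2,2,6,6-tetramethylpiperidin-1-oxyl (5 mol %), N-methylimidazole (10 mol %), air, MeCN, rt
Reagents that add atoms: none
Why: Aerobic copper/nitroxyl-catalysed oxidative lactonization oxidizes only the unhindered primary alcohol, the aldehyde is trapped by the C18 hydroxyl as a lactol, and this is oxidized to ring E under neutral conditions that leave C18 untouched.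

Step 17
Reactants: 33 bis-lactone lacking the C20 methyl
Product: 35 target CNP0232452.4 (9R,10R,11S,12R,13R,18R,20S), via lithium ring E enolate 34 (not isolated)
Conditions: LiN(iPr)2 (1.05 equiv), THF, −78 °C, 20 min; MeI (3 equiv), −78 °C; AcOH quench at −78 °C
Reagents that add atoms: iodomethane CI
Why: Enolate alkylation in which one equivalent of base kinetically deprotonates the unsubstituted ring E methylene in preference to the hindered tertiary C13–H, and MeI approaches anti to the C18 pyrrolyl group, giving the trans (18R,20S) lactone; any ring D enolate is reprotonated from the convex face on the cold quench, keeping 13R.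

## Compound list

1 | 4-methoxyphenol | COc1ccc(O)cc1 | starting material
2 | 4,4-dimethoxycyclohexa-2,5-dien-1-one | COC1(OC)C=CC(=O)C=C1 | intermediate
3 | ethylzinc enolate of 4 (O–Zn on C9a; C9a=C9 and C1=C12 double bonds) | CC[C@H]1C(OC)(OC)C=CC(O[Zn]CC)=C1 | intermediate
4 | (R)-5-ethyl-4,4-dimethoxycyclohex-2-en-1-one | CC[C@H]1C(OC)(OC)C=CC(=O)C1 | intermediate
5 | 1-chloro-4-iodobutane | ClCCCCI | starting material
6 | lithium cross-conjugated dienolate of 4 | CC[C@H]1C(OC)(OC)C=CC([O-])=C1.[Li+] | intermediate
7 | (5R,6R)-6-(4-chlorobutyl)-5-ethyl-4,4-dimethoxycyclohex-2-en-1-one | CC[C@H]1C(OC)(OC)C=CC(=O)[C@@H]1CCCCCl | intermediate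
8 | tert-butyl propanoate | CCC(=O)OC(C)(C)C | starting material
9 | lithium enolate of tert-butyl propanoate | C/C=C(\OC(C)(C)C)[O-].[Li+] | intermediate
10 | lithium C9a=C1 enolate of adduct 11 | CC[C@H]1C(OC)(OC)[C@H](C(C)C(=O)OC(C)(C)C)C=C([O-])[C@@H]1CCCCCl.[Li+] | intermediate
11 | tert-butyl 2-[(1S,3R,4R)-4-(4-chlorobutyl)-3-ethyl-2,2-dimethoxy-5-oxocyclohexyl]propanoate (C13 epimers) | CC[C@H]1C(OC)(OC)[C@H](C(C)C(=O)OC(C)(C)C)CC(=O)[C@@H]1CCCCCl | intermediate
12 | hydroxy ketal: C9a alcohol of 11 (C9a epimers) | CC[C@H]1C(OC)(OC)[C@H](C(C)C(=O)OC(C)(C)C)CC(O)[C@@H]1CCCCCl | intermediate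
13 | hydroxy ketone: C11 ketone, C9a alcohol, core array at C9, C10, C12 | CC[C@H]1C(=O)[C@H](C(C)C(=O)OC(C)(C)C)CC(O)[C@@H]1CCCCCl | intermediate
14 | diol ester: 11β-hydroxyl cis to the C12 side chain and trans to ethyl | CC[C@H]1[C@H](O)[C@H](C(C)C(=O)OC(C)(C)C)CC(O)[C@@H]1CCCCCl | intermediate
15 | hydroxy lactone: cis-fused γ-lactone (ring D) on ring C, 9a-hydroxyl, 9-(4-chlorobutyl), 10-ethyl, 13-methyl | CC[C@H]1[C@@H]2OC(=O)C(C)[C@@H]2CC(O)[C@@H]1CCCCCl | intermediate
16 | keto lactone: C9a ketone of 15 | CC[C@H]1[C@@H]2OC(=O)C(C)[C@@H]2CC(=O)[C@@H]1CCCCCl | intermediate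
17 | lithium C9a=C1 enolate of 16 | CC[C@H]1[C@@H]2OC(=O)C(C)[C@@H]2C=C([O-])[C@@H]1CCCCCl.[Li+] | intermediate
18 | C1-allyl keto lactone | CC[C@H]1[C@@H]2OC(=O)C(C)[C@@H]2C(CC=C)C(=O)[C@@H]1CCCCCl | intermediate
19 | ozonide (1,2,4-trioxolane) of 18 | CC[C@H]1[C@@H]2OC(=O)C(C)[C@@H]2C(CC3OCOO3)C(=O)[C@@H]1CCCCCl | intermediate
20 | keto aldehyde: C1–CH2–CHO, C9a ketone | CC[C@H]1[C@@H]2OC(=O)C(C)[C@@H]2C(CC=O)C(=O)[C@@H]1CCCCCl | intermediate
21 | NH-pyrrole: rings A, C, D with 4-chlorobutyl on C9 | CC[C@H]1[C@@H]2OC(=O)C(C)[C@@H]2c2cc[nH]c2[C@@H]1CCCCCl | intermediate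
22 | sodium pyrrolide of 21 | CC[C@H]1[C@@H]2OC(=O)C(C)[C@@H]2c2cc[n-]c2[C@@H]1CCCCCl.[Na+] | intermediate
23 | tetracyclic pyrrole lactone, rings A–D, C3–H (C13 epimers) | CC[C@H]1[C@@H]2OC(=O)C(C)[C@@H]2c2ccn3c2[C@@H]1CCCC3 | intermediate
24 | lithium ring D enolate of 23 | CC[C@H]1[C@@H]2OC([O-])=C(C)[C@@H]2c2ccn3c2[C@@H]1CCCC3.[Li+] | intermediate
25 | (9R,10R,11S,12R,13R)-tetracyclic pyrrole lactone, C3–H | CC[C@H]1[C@@H]2OC(=O)[C@H](C)[C@@H]2c2ccn3c2[C@@H]1CCCC3 | intermediate
26 | C3 dimethyliminium chloride of 25 | CC[C@H]1[C@@H]2OC(=O)[C@H](C)[C@@H]2c2cc(C=[N+](C)C)n3c2[C@@H]1CCCC3.[Cl-] | intermediate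
27 | C3-carbaldehyde of 25 | CC[C@H]1[C@@H]2OC(=O)[C@H](C)[C@@H]2c2cc(C=O)n3c2[C@@H]1CCCC3 | intermediate
28 | diisopinocampheylborinate of 29 | CC[C@H]1[C@@H]2OC(=O)[C@H](C)[C@@H]2c2cc([C@H](OB([C@H]4C[C@H]5C[C@@H]([C@@H]4C)C5(C)C)[C@H]4C[C@H]5C[C@@H]([C@@H]4C)C5(C)C)CC=C)n3c2[C@@H]1CCCC3 | intermediate
29 | (18R)-homoallylic alcohol | CC[C@H]1[C@@H]2OC(=O)[C@H](C)[C@@H]2c2cc([C@H](O)CC=C)n3c2[C@@H]1CCCC3 | intermediate
30 | O-boryl, C21-boryl adduct of 29 with two 9-borabicyclo[3.3.1]nonyl groups | CC[C@H]1[C@@H]2OC(=O)[C@H](C)[C@@H]2c2cc([C@H](OB4C5CCCC4CCC5)CCCB4C5CCCC4CCC5)n3c2[C@@H]1CCCC3 | intermediate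
31 | (18R)-1,4-diol | CC[C@H]1[C@@H]2OC(=O)[C@H](C)[C@@H]2c2cc([C@H](O)CCCO)n3c2[C@@H]1CCCC3 | intermediate
32 | ring E lactol (C21 hemiacetal) | CC[C@H]1[C@@H]2OC(=O)[C@H](C)[C@@H]2c2cc([C@H]3CCC(O)O3)n3c2[C@@H]1CCCC3 | intermediate
33 | bis-lactone lacking the C20 methyl (18R) | CC[C@H]1[C@@H]2OC(=O)[C@H](C)[C@@H]2c2cc([C@H]3CCC(=O)O3)n3c2[C@@H]1CCCC3 | intermediate
34 | lithium ring E enolate of 33 | CC[C@H]1[C@@H]2OC(=O)[C@H](C)[C@@H]2c2cc([C@H]3CC=C([O-])O3)n3c2[C@@H]1CCCC3.[Li+] | intermediate
35 | CNP0232452.4 (9R,10R,11S,12R,13R,18R,20S) | CC[C@H]1[C@@H]2OC(=O)[C@H](C)[C@@H]2c2cc([C@H]3C[C@H](C)C(=O)O3)n3c2[C@@H]1CCCC3 | target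

## Step count and risks

Total steps: 17. Longest linear sequence: 17 steps (1 to 35); compounds 5 and 8 are bought.

Steps most likely to fail:

Step 4 (Michael addition). The β-carbon of 7 sits next to the ketal carbon, so 1,2-addition or α′-proton transfer may compete. Fallback: setting out from 7, copper-catalysed conjugate addition of isopropenylmagnesium bromide (CuBr·SMe2, THF, −40 °C) gives isopropenyl ketone F1 with the same anti-to-ethyl axial delivery. NaBH4 then aq. HCl, as in step 5, gives hydroxy ketone F2, and a second NaBH4 reduction gives diol F3. Hydroboration of the 1,1-disubstituted alkene with 9-borabicyclo[3.3.1]nonane followed by buffered H2O2 gives triol F4 (C13 epimers). Oxidation with catalytic (nPr4N)RuO4 and N-methylmorpholine N-oxide turns the 1,4-diol into the γ-lactone and the C9a alcohol into the ketone, returning to the route at 16.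

Step 11 (seven-membered N-alkylation). Intermolecular alkylation or elimination may compete with ring closure. Fallback: setting out from 18, NaN3 in DMF gives azido allyl ketone F5, and ozonolysis (O3; Me2S) gives azido keto aldehyde F6. Staudinger reduction (PPh3, THF/H2O) gives amino keto aldehyde F7, which in dilute AcOH/toluene condenses with the ring ketone and the aldehyde in an intramolecular Paal–Knorr reaction. This forms rings A and B in one operation and returns to the route at 23 (step 12 then follows unchanged).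

Step 17 (chemoselective, trans-selective methylation). Deprotonation at C13 or incomplete trans selectivity would give mixtures. Fallback: setting out from 25, Friedel–Crafts acylation at C3 with commercial (S)-methylsuccinic anhydride (AlCl3, CH2Cl2, 0 °C, attack at the less hindered carbonyl) gives keto acid F8, which already carries the 20S methyl. Reagent-controlled reduction of the pyrrolyl ketone with diisopinocampheylborane (intramolecular hydride delivery from the acyloxyborane, enantiomer chosen for 18R) gives hydroxy acid F9, which lactonizes on mild acidification and returns to the route at 35 with no enolate chemistry near C13.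

## Further compounds

F1 | step 4 | isopropenyl ketone: (3S,4R,5R)-type adduct of 7 with isopropenyl on C12 | CC[C@H]1C(OC)(OC)[C@H](C(C)=C)CC(=O)[C@@H]1CCCCCl
F2 | step 4 | hydroxy ketone: C11 ketone, C9a alcohol, C12 isopropenyl | CC[C@H]1C(=O)[C@H](C(C)=C)CC(O)[C@@H]1CCCCCl
F3 | step 4 | diol: 11β-hydroxyl, C9a alcohol, C12 isopropenyl | CC[C@H]1[C@H](O)[C@H](C(C)=C)CC(O)[C@@H]1CCCCCl
F4 | step 4 | triol: C12–CH(CH3)–CH2OH, 11β-hydroxyl, C9a alcohol | CC[C@H]1[C@H](O)[C@H](C(C)CO)CC(O)[C@@H]1CCCCCl
F5 | step 11 | azido allyl ketone: 18 with azide in place of chloride | CC[C@H]1[C@@H]2OC(=O)C(C)[C@@H]2C(CC=C)C(=O)[C@@H]1CCCCN=[N+]=[N-]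
F6 | step 11 | azido keto aldehyde | CC[C@H]1[C@@H]2OC(=O)C(C)[C@@H]2C(CC=O)C(=O)[C@@H]1CCCCN=[N+]=[N-]
F7 | step 11 | amino keto aldehyde | CC[C@H]1[C@@H]2OC(=O)C(C)[C@@H]2C(CC=O)C(=O)[C@@H]1CCCCN
F8 | step 17 | keto acid: 25 acylated at C3 with (S)-3-carboxybutanoyl | CC[C@H]1[C@@H]2OC(=O)[C@H](C)[C@@H]2c2cc(C(=O)C[C@H](C)C(O)=O)n3c2[C@@H]1CCCC3
F9 | step 17 | (18R,20S)-hydroxy acid | CC[C@H]1[C@@H]2OC(=O)[C@H](C)[C@@H]2c2cc([C@H](O)C[C@H](C)C(O)=O)n3c2[C@@H]1CCCC3
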